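**Plan**

1. Retrosynthesis: the aryl ether O–CH2 bond is cut first (isofraxidin plus an oxolane diol); then the oxolane is cut at C3–C4 and O1–C2 together (oxolane numbering: O1, C2 bearing CH2OAr, C3 bearing CH3/OH, C4 H2, C5 bearing the 2-methylprop-1-enyl group).
2. Enabling feature: the edge C3–C2–CH2 carries oxygen on three atoms in a row (C3–OH, C2–O1, CH2–O). This is the footprint of an acetyl oxirane attacked at its C=O and at its inner ring carbon, while O1–C5–C4 is a 2-oxidoalkyl carbanion, so an anionic [3+2] annulation driven by oxirane strain release closes the ring.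
3. Forward: chloromethyl enone → chlorohydrin; glycidate → Weinreb amide → acetyl oxirane; the two fragments are joined to the oxolane diol (the only ring made; the coumarin is bought); a Mitsunobu etherification ends the route. No protecting groups are used.
4. Stereochemistry: C5 from a CBS reduction (reagent control); C2 from methyl (R)-glycidate, taken with inversion in the ring closure; C3 from chelation-controlled addition to the ketone.

Key step: step 5

Remark (assumption): the C-metalated alkoxides made from the chlorohydrin are taken to persist at −78 °C long enough to be trapped, as is known for the dilithio reagents from simple chlorohydrins. Isofraxidin, methyl (R)-glycidate and the alkenyl Grignard solution are bought.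

**Step 1**
Reactants: 1 2-chloro-N-methoxy-N-methylacetamide; 2 (2-methylprop-1-en-1-yl)magnesium bromide
Product: 3 1-chloro-4-methylpent-3-en-2-one
Conditions: THF, −20 to 0 °C; then 1 M HCl
Reagents that add atoms: none
Why: Weinreb ketone synthesis: the magnesium-chelated tetrahedral adduct holds until the acid quench, so the alkenyl Grignard reagent adds once and the chloromethyl ketone is released without over-addition.

**Step 2**
Reactants: 3 1-chloro-4-methylpent-3-en-2-one
Product: 4 (S)-1-chloro-4-methylpent-3-en-2-ol
Conditions: (S)-2-methyl-CBS-oxazaborolidine (C18H20BNO, 10 mol %), catecholborane, toluene, −78 °C; then H2O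
Reagents that add atoms: none
Why: Corey–Bakshi–Shibata reduction: hydride is delivered 1,2 to the carbonyl face fixed by the catalyst, with the alkenyl group as the large and CH2Cl as the small substituent, which should give the (S)-chlorohydrin (new stereocenter under reagent control).

**Step 3**
Reactants: 5 methyl (R)-oxirane-2-carboxylate
Product: 6 (R)-N-methoxy-N-methyloxirane-2-carboxamide
Conditions: MeNHOMe·HCl, i-PrMgCl, THF, −20 °C; then H2O
Reagents that add atoms: N,O-dimethylhydroxylamine hydrochloride (CNOC.Cl)
Why: Ester aminolysis by the chloromagnesium amide (Weinreb amide formation): at −20 °C acyl substitution should outrun oxirane opening, and the stereocenter is not touched.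

**Step 4**
Reactants: 6 (R)-N-methoxy-N-methyloxirane-2-carboxamide
Product: 7 (R)-1-(oxiran-2-yl)ethan-1-one
Conditions: MeMgBr, THF, −78 to −20 °C; then H2O (pH 7 buffer); product kept as a dried solution
Reagents that add atoms: methylmagnesium bromide (C[Mg]Br)
Why: Weinreb ketone synthesis, a known conversion of oxiranyl Weinreb amides: one methyl group is transferred through the stable chelate, which gives the epoxy ketone with the oxirane and its configuration intact.

**Step 5**
Reactants: 4 (S)-1-chloro-4-methylpent-3-en-2-ol; 7 (R)-1-(oxiran-2-yl)ethan-1-one
Product: 11 (2S,3R,5R)-2-(hydroxymethyl)-3-methyl-5-(2-methylprop-1-en-1-yl)oxolan-3-ol, via dilithio dianion 8 (not isolated), via alkylmagnesium bromide 9 (not isolated), via epoxy dialkoxide 10 (not isolated)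
Conditions: n-BuLi (1 equiv), THF, −78 °C; LiC10H8 (2 equiv), −78 °C; MgBr2·OEt2 (1 equiv); 7, −78 to −40 °C; then 23 °C; then H2O
Reagents that add atoms: none
Why: Deprotonation and two-electron chloride–lithium exchange turn 4 into the 2-oxidoalkyl carbanion 8 (a C–C–O three-atom donor), which after exchange to magnesium (9) adds to the ketone of 7 and leaves the oxirane intact; on warming, the C5 alkoxide of 10 opens the strained oxirane at its inner carbon and the primary alkoxide is released. The closest known reaction types are the addition of 2-oxidoalkyllithium reagents made from chlorohydrins to ketones (giving 1,3-diols) and the cyclisation of 4,5-epoxy alkoxides to 2-(hydroxymethyl)oxolanes. The oxolane closes in the 5-exo-tet mode, the breaking oxirane C–O bond lying outside the new ring. C3 is set in the carbonyl addition by the five-membered magnesium chelate of the ketone oxygen and the oxirane oxygen (Cram cyclic model; the carbanion enters on the face of the oxirane C–H, away from its CH2), C2 is the (R)-oxirane carbon taken with inversion in the ring closure, and C5 is carried unchanged from 4. The step needs carbonyl attack before oxirane attack by the carbanion, which the activated α-oxygenated ketone and −78 °C secure, and 5-exo in place of 6-endo opening, which the four-atom tether and the fully substituted C3 favour.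

**Step 6**
Reactants: 11 (2S,3R,5R)-2-(hydroxymethyl)-3-methyl-5-(2-methylprop-1-en-1-yl)oxolan-3-ol; 12 isofraxidin (7-hydroxy-6,8-dimethoxy-2H-chromen-2-one)
Product: 13 7-{[(2S,3R,5R)-3-hydroxy-3-methyl-5-(2-methylprop-1-en-1-yl)oxolan-2-yl]methoxy}-6,8-dimethoxy-2H-chromen-2-one
Conditions: PPh3, DIAD, THF, 0 to 23 °C
Reagents that add atoms: none
Why: Mitsunobu etherification: only the primary alcohol is activated as its oxyphosphonium ion and displaced by the acidic phenol, while the tertiary alcohol and the three stereocenters stay untouched.

**Compound list**

1 | 2-chloro-N-methoxy-N-methylacetamide | CON(C)C(=O)CCl | starting material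
2 | (2-methylprop-1-en-1-yl)magnesium bromide (THF solution) | CC(C)=C[Mg]Br | starting material
3 | 1-chloro-4-methylpent-3-en-2-one | CC(C)=CC(=O)CCl | intermediate
4 | (S)-1-chloro-4-methylpent-3-en-2-ol | CC(C)=C[C@H](O)CCl | intermediate
5 | methyl (R)-oxirane-2-carboxylate (methyl (R)-glycidate) | COC(=O)[C@H]1CO1 | starting material
6 | (R)-N-methoxy-N-methyloxirane-2-carboxamide | CON(C)C(=O)[C@H]1CO1 | intermediate
7 | (R)-1-(oxiran-2-yl)ethan-1-one | CC(=O)[C@H]1CO1 | intermediate
8 | lithium (2R)-1-lithio-4-methylpent-3-en-2-olate (C,O-dilithio dianion of 4; spatial arrangement of 4 kept, the descriptor changes only through ranking) | CC(C)=C[C@H](O[Li])C[Li] | intermediate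
9 | lithium (2S)-1-(bromomagnesio)-4-methylpent-3-en-2-olate | CC(C)=C[C@H](O[Li])C[Mg]Br | intermediate
10 | bromomagnesium lithium (2R,4R)-6-methyl-2-[(2R)-oxiran-2-yl]hept-5-ene-2,4-diolate (tertiary O–MgBr, secondary O–Li) | CC(C)=C[C@H](O[Li])C[C@@](C)(O[Mg]Br)[C@H]1CO1 | intermediate
11 | (2S,3R,5R)-2-(hydroxymethyl)-3-methyl-5-(2-methylprop-1-en-1-yl)oxolan-3-ol | OC[C@@H]1O[C@@H](C=C(C)C)C[C@@]1(C)O | intermediate
12 | isofraxidin (7-hydroxy-6,8-dimethoxy-2H-chromen-2-one) | COc1cc2ccc(=O)oc2c(OC)c1O | starting material
13 | 7-{[(2S,3R,5R)-3-hydroxy-3-methyl-5-(2-methylprop-1-en-1-yl)oxolan-2-yl]methoxy}-6,8-dimethoxy-2H-chromen-2-one | COc1cc2ccc(=O)oc2c(OC)c1OC[C@@H]1O[C@@H](C=C(C)C)C[C@@]1(C)O | target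

**Step count and risks**

Total steps: 6. Longest linear sequence: 4 steps (steps 1, 2, 5, 6; the branch through steps 3, 4, 5, 6 is equally long).

Steps most likely to fail:

1. Step 5. What may go wrong: β-elimination of the C-metalated alkoxide before it meets the ketone; deprotonation of the methyl ketone in place of addition; loss of facial control if the magnesium chelate does not form; bromide opening or 6-endo opening of the oxirane during the closure. Fallback: it sets out from 7 and returns to the route at 11, making the C3–C4 bond and the O1–C2 bond in separate, individually known steps. Commercial mesityl oxide (4-methylpent-3-en-2-one) is deprotonated at its methyl ketone carbon with LiN(i-Pr)2 (THF, −78 °C) to lithium 4-methylpenta-1,3-dien-2-olate F1. This enolate is added at −78 °C to 7 premixed with MgBr2·OEt2 (chelation-controlled aldol addition, cold quench) to give (6R)-6-hydroxy-2-methyl-6-[(2R)-oxiran-2-yl]hept-2-en-4-one F2. Reagent-controlled CBS reduction of the enone carbonyl ((S)-2-methyl-CBS-oxazaborolidine, catecholborane, toluene, −78 °C) should give (2R,4R)-6-methyl-2-[(2R)-oxiran-2-yl]hept-5-ene-2,4-diol F3. A catalytic amount of camphorsulfonic acid (CH2Cl2, 0 °C) then closes the oxolane by 5-exo opening with inversion to give 11.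

2. Step 2. What may go wrong: weak enantioface discrimination, because the chloromethyl group and the trisubstituted alkenyl group may not differ enough in effective size, and competing conjugate reduction. Fallback: it sets out from 3 and returns at 4, using resolution in place of asymmetric reduction. Luche reduction (NaBH4, CeCl3·7H2O, MeOH, 0 °C) gives rac-1-chloro-4-methylpent-3-en-2-ol F4. Acylation with vinyl acetate and Candida antarctica lipase B (MTBE, 23 °C) should, by the usual size rule for secondary alcohols, convert the (S)-alcohol to (S)-1-chloro-4-methylpent-3-en-2-yl acetate F5, which is separated from the unreacted (R)-alcohol. The acetate is cleaved under neutral conditions by the same lipase in methanol to give 4; base is avoided because it would close the chlorohydrin to the oxirane.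

3. Step 3. What may go wrong: attack of the magnesium amide or of chloride at the oxirane CH2 in place of the ester carbonyl, and loss of the small, water-soluble amide on work-up. Fallback: it sets out from 5 and returns at 6 by way of the carboxylate. Saponification (KOH, EtOH, 0 °C) gives potassium (R)-oxirane-2-carboxylate F6, which is coupled with MeNHOMe·HCl through the mixed anhydride (pivaloyl chloride, N-methylmorpholine, THF, −10 °C) to give 6, so that no strongly basic amide nucleophile meets the oxirane.

**Further compounds**

F1 | step 5 | lithium 4-methylpenta-1,3-dien-2-olate | C=C(O[Li])C=C(C)C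
F2 | step 5 | (6R)-6-hydroxy-2-methyl-6-[(2R)-oxiran-2-yl]hept-2-en-4-one | CC(C)=CC(=O)C[C@@](C)(O)[C@H]1CO1
F3 | step 5 | (2R,4R)-6-methyl-2-[(2R)-oxiran-2-yl]hept-5-ene-2,4-diol | CC(C)=C[C@H](O)C[C@@](C)(O)[C@H]1CO1
F4 | step 2 | rac-1-chloro-4-methylpent-3-en-2-ol | CC(C)=CC(O)CCl
F5 | step 2 | (S)-1-chloro-4-methylpent-3-en-2-yl acetate | CC(=O)O[C@@H](C=C(C)C)CCl
F6 | step 3 | potassium (R)-oxirane-2-carboxylate | [K+].[O-]C(=O)[C@H]1CO1
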